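## The problem

The target is a bicyclo[3.3.1]nonane-2,4,9-trione: ring A (C1, C2, C3, C4, C5, C9) is an enolised β-triketone carrying the 3-hydroxybenzoyl group on C3, and ring B (C1, C8, C7, C6, C5, C9) is a cyclohexanone chair that shares C1, C9 and C5 with ring A. There are four stereocentres: the prenylated quaternary bridgeheads C1 (S) and C5 (S), the quaternary C8 (S; methyl axial, homoprenyl equatorial) and C7 (R; prenyl equatorial). C1 and C8 are directly bonded quaternary carbons, and the bond between them is the hardest one in the molecule. The stereocentres help one another: C5 can only be formed on the face of ring A already occupied by the C8 substituent of C1, and C7 is epimerisable as long as it carries a carbonyl group and then prefers the equatorial position, so only the C1/C8 relationship and the absolute configuration need a dedicated stereochemical event. The four trisubstituted alkenes exclude strong acid, electrophilic oxidants and hydrogenation. The acidic β-triketone is prone to O-alkylation, condensation with amines and retro-Claisen cleavage, and the phenol must be masked. The enabling feature is that C5 is a nucleophilic enol carbon of a dearomatised acylphloroglucinol while C6 is an unsubstituted CH2 next to C7, so that a formyl group on C7 (a latent prenyl) turns C6–C7 into the acceptor of a Michael addition that closes ring B.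

## Retrosynthesis

**30 ⇒ 29.** The phenol O–Si bond is cut last. A triisopropylsilyl ether is chosen over a tert-butyldimethylsilyl ether because it must survive aqueous KOH (prenylation), i-Bu2AlH, an amide base and a Grignard reagent. The forward step needs only buffered fluoride.

**29 ⇒ 24.** The C7 prenyl group is traced back through the allyl compound 28, the allylic acetate 27 and the carbinol 25 to the C7 aldehyde 24. C7 arises in the ring closure as an enolate carbon, so it must first carry a carbonyl group. The forward sequence (vinyl addition, acetylation, palladium–formate reduction, cross-metathesis) adds three carbons without touching the bridgeheads.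

**24 ⇒ 23 (key disconnection).** The C5–C6 bond is cut, opening ring B to the dearomatised acylphloroglucinol 23, which carries a 2-substituted acrolein on C8. The neighbouring cut, C1–C8 within the bicycle, would require a ring-closing Michael addition onto a fully substituted β-carbon. It would create the vicinal quaternary pair in the closing event with no control over which of methyl and homoprenyl ends axial. Cutting C5–C6 leaves an unhindered CH2 acceptor and removes one ring and two stereocentres. The forward step must be C-selective and 6-endo, and must leave C7 equatorial.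

**23 ⇒ 22 ⇒ 21.** The C1–C8 bond is cut by a retro-Claisen step to the aryl allyl ether 21. The intramolecular, ordered transition state is what makes two adjacent quaternary carbons accessible, and the alkene geometry of 21 translates into the C1/C8 relationship. The arene of 21 has a mirror plane, so the rearrangement gives racemic 22. A resolution to 23 is accepted as the price of starting from a symmetric aromatic ring that already contains every carbon and oxygen of ring A.

**21 ⇒ 11 + 18.** The ether C–O bond is cut to the diprenylated aroylphloroglucinol 11 and the allylic alcohol 18 (Mitsunobu). The ester of the coupled product 19 is adjusted through alcohol 20 to the enal 21. The ester is kept until after the coupling so that the two oxygenated carbons on the alkene never have to be differentiated.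

**18 ⇒ 17 ⇒ 12 + 13.** The tetrasubstituted alkene is cut at the bond between C3 and the homoprenyl carbon, and at C2–CH2. syn-Carbocupration of methyl but-2-ynoate 13 with the organocopper from homoprenyl bromide 12, then trapping with an iodomethylboronate, gives allylboronate 17. Oxidation gives 18. Homoprenyl and the CH2O carbon are cis by construction.

**11 ⇒ 9 + 10; 9 ⇒ 8 ⇒ 2 + 5.** Two aryl C–prenyl bonds are cut (aqueous-base C-prenylation of 9 with two equivalents of prenyl bromide 10). The aryl–carbonyl bond is then cut to the lithiated tris-MOM ether of phloroglucinol (2, from 1) and the silyl-protected acid 5 (from 3). An aryllithium acylation is preferred to a Friedel–Crafts reaction because the silyl ether would not survive AlCl3 and could not be installed selectively afterwards.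

## Roads not taken

Alternative 1: The cut is C7–C8. In the forward key step Fe(acac)3 (trivalent iron) and PhSiH3 transfer a hydrogen atom to the 1,1-disubstituted alkene of dione A1. The tertiary C8 radical then adds to the enal β-carbon to give A2.
- Merits: the hindered bond next to a quaternary centre forms under neutral conditions, and the C7 CH2CHO group of A2 is one Wittig step from prenyl. This is shorter than the four-step formyl-to-prenyl sequence of the chosen plan.
- Weak points: the C8 radical is planar, and methyl and homoprenyl differ little in size, so the C8 configuration is poorly defined. The prenyl and homoprenyl alkenes can also accept hydrogen atoms. A2 lacks the C4 oxygen, the C5 prenyl group and the C3 aroyl group, all of which must be added to a hindered bicycle (oxidation, bridgehead metalation, acylation), roughly six further steps.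
- Comparison: against the shorter C7 elaboration, the chosen plan sets C8 control by alkene geometry in a chair Claisen and a key product that already carries every ring substituent.

Alternative 2: The cut is C4–C5. Ph3PAuNTf2 (monovalent gold) activates the ethoxy ynone of enol silane A3, and C5 attacks C4 in a 6-endo-dig closure to give vinylogous ester A4.
- Merits: the closure is catalytic, mild, and reliable for hindered bridgeheads. It is probably more dependable as a ring closure than an enolate Michael addition, and its substrate could be made enantioselectively without a resolution. In these respects it is better.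
- Weak points: A3 is a cyclohexanone that already holds the C1/C8 vicinal quaternary pair and C7, so the central difficulty is moved into a long substrate synthesis. A4 still needs C3 metalation and aroylation, and removal of the enol ether under forcing conditions.
- Comparison: the chosen plan sets against it the economy of taking ring A, its three oxygens and the aroyl group from one cheap arene, and of making C1–C8 by a sigmatropic shift. It pays with the loss of half the material at the resolution.

Alternative 3: The cut is C2–C3. KOtBu deprotonates the aroylacetyl chain of keto ester A5, and the carbanion attacks the C1 methyl ester to give A6, the silyl ether of the target.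
- Merits: the endgame is the shortest of all (one deprotection), and no late C3 acylation or C7 homologation is needed. In this respect it is clearly superior.
- Weak points: A5 needs a cyclohexanone with both α-carbons quaternary plus the C7/C8 pair, again a long stereocontrolled synthesis. The ester to be attacked is neopentyl and flanked by a quaternary centre. The non-enolisable 1,3-diketone at C5 invites retro-Claisen cleavage by alkoxide.
- Comparison: the chosen plan has a longer endgame, but its ring closure is onto an unhindered CH2 and its precursor comes from aromatic material in few operations.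

Key step: step 13

Assumption: β-triketones and vinylogous acids are drawn as one enol tautomer although each is a rapidly equilibrating mixture; stereodescriptors refer to the drawn form, and "target numbering" means C1–C9 as used above.

## Route

Step 1
Reactants: 1 phloroglucinol
Product: 2 1,3,5-tris(methoxymethoxy)benzene
Conditions: MOMCl, i-Pr2NEt, DMF, 0 °C → rt
Reagents that add atoms: chloromethyl methyl ether, COCCl
Why: Threefold O-alkylation of the phenol with the hard chloromethyl ether (Williamson type); the acetals later direct ortho-lithiation and come off under acid that an aryl silyl ether tolerates.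

Step 2
Reactants: 3 3-hydroxybenzoic acid
Product: 5 3-[(triisopropylsilyl)oxy]benzoic acid, via bis-silylated ester 4 (not isolated)
Conditions: TIPSCl, imidazole, DMF, rt; then K2CO3, THF/MeOH/H2O, 0 °C; citric acid work-up
Reagents that add atoms: chlorotriisopropylsilane, CC(C)[Si](Cl)(C(C)C)C(C)C
Why: Silylation of phenol and acid, then selective hydrolysis of the labile silyl ester by aqueous carbonate; the bulky aryl silyl ether is kept because it resists the aqueous alkali of step 5.

Step 3
Reactants: 2 1,3,5-tris(methoxymethoxy)benzene; 5 3-[(triisopropylsilyl)oxy]benzoic acid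
Product: 8 [2,4,6-tris(methoxymethoxy)phenyl]{3-[(triisopropylsilyl)oxy]phenyl}methanone, via acid chloride 6 (not isolated), via aryllithium 7 (not isolated)
Conditions: 5, (COCl)2, cat. DMF, CH2Cl2, 0 °C → rt, evaporate; 2, n-BuLi, THF, 0 °C; then 7 added to 6, THF, −78 °C
Reagents that add atoms: none
Why: Directed ortho-lithiation between two MOM ethers, then acylation of the aryllithium by the acid chloride; the ketone, flanked by two ortho acetal oxygens, is too hindered for a second addition under inverse addition at −78 °C.

Step 4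
Reactants: 8 [2,4,6-tris(methoxymethoxy)phenyl]{3-[(triisopropylsilyl)oxy]phenyl}methanone
Product: 9 (2,4,6-trihydroxyphenyl){3-[(triisopropylsilyl)oxy]phenyl}methanone
Conditions: cat. conc. HCl, MeOH, 45 °C
Reagents that add atoms: none
Why: Acid-catalysed acetal exchange removes the three phenolic MOM groups; aryl triisopropylsilyl ethers are stable to dilute acid in methanol.

Step 5
Reactants: 9 (2,4,6-trihydroxyphenyl){3-[(triisopropylsilyl)oxy]phenyl}methanone; 10 prenyl bromide (1-bromo-3-methylbut-2-ene)
Product: 11 [2,4,6-trihydroxy-3,5-bis(3-methylbut-2-en-1-yl)phenyl]{3-[(triisopropylsilyl)oxy]phenyl}methanone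
Conditions: 10 (2.1 equiv in all), 5% aq. KOH, 0 °C
Reagents that add atoms: prenyl bromide (second equivalent of 10), CC(C)=CCBr
Why: Twofold C-prenylation of the phloroglucinol polyanion in water, the standard entry to 3,5-diprenylated acylphloroglucinols; each of the two free ring carbons takes one prenyl group from one equivalent of 10. Water solvates the phenoxide oxygens and favours C- over O-alkylation, and 11 is separated from mono- and over-prenylated material.

Step 6
Reactants: 12 5-bromo-2-methylpent-2-ene (homoprenyl bromide); 13 methyl but-2-ynoate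
Product: 17 methyl (2E)-3,7-dimethyl-2-[(4,4,5,5-tetramethyl-1,3,2-dioxaborolan-2-yl)methyl]octa-2,6-dienoate, via homoprenylmagnesium bromide 14 (not isolated), via homoprenylcopper 15 (not isolated), via alkenylcopper 16 (not isolated)
Conditions: Mg, THF, rt; CuBr·SMe2, THF, −78 → −40 °C; 13, −78 °C; then HMPA, ICH2Bpin, −78 °C → rt
Reagents that add atoms: 2-(iodomethyl)-4,4,5,5-tetramethyl-1,3,2-dioxaborolane, CC1(C)OB(CI)OC1(C)C
Why: syn-Carbocupration of the ynoate at −78 °C places homoprenyl and copper cis, and alkylation of the configurationally stable α-alkoxycarbonyl alkenylcopper (monovalent copper) by the iodomethylboronate with HMPA proceeds with retention, a known route to tetrasubstituted 2-alkoxycarbonyl allylboronates; this geometry later becomes the C8 configuration.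

Step 7
Reactants: 17 methyl (2E)-3,7-dimethyl-2-[(4,4,5,5-tetramethyl-1,3,2-dioxaborolan-2-yl)methyl]octa-2,6-dienoate
Product: 18 methyl (2E)-2-(hydroxymethyl)-3,7-dimethylocta-2,6-dienoate
Conditions: NaBO3·4H2O, THF/H2O, rt
Reagents that add atoms: sodium perborate tetrahydrate (NaBO3·4H2O), [Na+].[Na+].O[B-]1(O)OO[B-](O)(O)OO1
Why: Perborate oxidation of the C–B bond (1,2-shift from boron to oxygen) occurs with retention and without allylic transposition; the near-neutral reagent spares the ester and the alkene geometry.

Step 8
Reactants: 11 [2,4,6-trihydroxy-3,5-bis(3-methylbut-2-en-1-yl)phenyl]{3-[(triisopropylsilyl)oxy]phenyl}methanone; 18 methyl (2E)-2-(hydroxymethyl)-3,7-dimethylocta-2,6-dienoate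
Product: 19 methyl (2E)-2-{[3,5-dihydroxy-2,6-bis(3-methylbut-2-en-1-yl)-4-{3-[(triisopropylsilyl)oxy]benzoyl}phenoxy]methyl}-3,7-dimethylocta-2,6-dienoate
Conditions: PPh3, DIAD, THF, 0 °C → rt
Reagents that add atoms: none
Why: Mitsunobu etherification of a primary allylic alcohol; only the hydroxyl para to the ketone is free of hydrogen bonding to the carbonyl and is the most acidic, so it is alkylated, and SN2′ attack is excluded because the γ-carbon is fully substituted.

Step 9
Reactants: 19 methyl (2E)-2-{[3,5-dihydroxy-2,6-bis(3-methylbut-2-en-1-yl)-4-{3-[(triisopropylsilyl)oxy]benzoyl}phenoxy]methyl}-3,7-dimethylocta-2,6-dienoate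
Product: 20 [2,6-dihydroxy-4-{[(2Z)-2-(hydroxymethyl)-3,7-dimethylocta-2,6-dien-1-yl]oxy}-3,5-bis(3-methylbut-2-en-1-yl)phenyl]{3-[(triisopropylsilyl)oxy]phenyl}methanone
Conditions: i-Bu2AlH (5 equiv), CH2Cl2, −78 °C; aq. potassium sodium tartrate
Reagents that add atoms: none
Why: 1,2-Reduction of the conjugated ester by the aluminium hydride; the first two equivalents convert the chelated phenols into aluminium phenoxides, which make the hindered diaryl ketone a doubly vinylogous carboxylate that should resist hydride at −78 °C.

Step 10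
Reactants: 20 [2,6-dihydroxy-4-{[(2Z)-2-(hydroxymethyl)-3,7-dimethylocta-2,6-dien-1-yl]oxy}-3,5-bis(3-methylbut-2-en-1-yl)phenyl]{3-[(triisopropylsilyl)oxy]phenyl}methanone
Product: 21 (2E)-2-{[3,5-dihydroxy-2,6-bis(3-methylbut-2-en-1-yl)-4-{3-[(triisopropylsilyl)oxy]benzoyl}phenoxy]methyl}-3,7-dimethylocta-2,6-dienal
Conditions: MnO2, CH2Cl2, rt
Reagents that add atoms: none
Why: Heterogeneous MnO2 oxidation of a primary allylic alcohol to the enal under neutral conditions, which leaves the chelated phenols, the prenyl groups and the alkene geometry (formyl cis to methyl) untouched.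

Step 11
Reactants: 21 (2E)-2-{[3,5-dihydroxy-2,6-bis(3-methylbut-2-en-1-yl)-4-{3-[(triisopropylsilyl)oxy]benzoyl}phenoxy]methyl}-3,7-dimethylocta-2,6-dienal
Product: 22 racemic (6S*)-6-[(3S*)-2-formyl-3,7-dimethylocta-1,6-dien-3-yl]-3,5-dihydroxy-4,6-bis(3-methylbut-2-en-1-yl)-2-{3-[(triisopropylsilyl)oxy]benzoyl}cyclohexa-2,4-dien-1-one
Conditions: PhMe (degassed), 110–120 °C, sealed tube
Reagents that add atoms: none
Why: Aromatic Claisen rearrangement to a prenylated ortho carbon; the ortho-dienone cannot re-aromatise (C1 is quaternary, the para position is blocked by the aroyl group) and settles as the cross-conjugated vinylogous acid. In the chair transition state the homoprenyl group cis to the CH2O carbon ends anti to the C1 prenyl group, which gives the (1S*,8S*) relationship in target numbering. The two ortho carbons are enantiotopic, so 22 is racemic.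

Step 12
Reactants: 22 racemic dearomatised enal (C1 S*, C8 S*)
Product: 23 (6S)-6-[(3S)-2-formyl-3,7-dimethylocta-1,6-dien-3-yl]-3,5-dihydroxy-4,6-bis(3-methylbut-2-en-1-yl)-2-{3-[(triisopropylsilyl)oxy]benzoyl}cyclohexa-2,4-dien-1-one (C1 S and C8 S in target numbering)
Conditions: preparative HPLC, amylose tris(3,5-dimethylphenylcarbamate) on silica, hexane/i-PrOH/HCO2H, rt
Reagents that add atoms: none
Why: Chromatographic resolution on a polysaccharide carbamate phase, routine for enolised polyprenylated acylphloroglucinols, with an acidic modifier to keep the vinylogous acid protonated. The (1S,8S) fraction is to be identified by chiroptical comparison after conversion of a sample to 30; the antipode is set aside.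

Step 13
Reactants: 23 (6S)-6-[(3S)-2-formyl-3,7-dimethylocta-1,6-dien-3-yl]-3,5-dihydroxy-4,6-bis(3-methylbut-2-en-1-yl)-2-{3-[(triisopropylsilyl)oxy]benzoyl}cyclohexa-2,4-dien-1-one
Product: 24 (1S,5S,7R,8S)-4-hydroxy-8-methyl-1,5-bis(3-methylbut-2-en-1-yl)-8-(4-methylpent-3-en-1-yl)-2,9-dioxo-3-{3-[(triisopropylsilyl)oxy]benzoyl}bicyclo[3.3.1]non-3-ene-7-carbaldehyde
Conditions: KN(SiMe3)2 (1.3 equiv), THF, −78 → 0 °C; then AcOH
Reagents that add atoms: none
Why: The amide base removes the vinylogous-acid proton of 23, and the charge of the potassium enolate is spread over the ring oxygens, the aroyl oxygen, C3 and C5. C5, its soft carbon terminus, adds to the unsubstituted CH2 terminus (C6) of the 2-substituted acrolein held on C8; the closest known reaction is the base-mediated intramolecular Michael addition of dearomatised acylphloroglucinols to enals that builds bicyclo[3.3.1]nonanes. Ring B (C1, C8, C7, C6, C5, C9) closes in a 6-endo-trig mode. C5 can be reached only from the face of ring A that carries the C8 chain on C1, so its S configuration follows from C1. The C7 aldehyde enolate is protonated by the remaining enol proton, and the slight excess of base keeps C7 epimerisable, so the formyl group settles equatorial on the ring B chair (7R, trans to the equatorial homoprenyl group) because the axial position points into ring A. The step needs C- over O-attack and 1,4- over 1,2-addition: the delocalised enolate is soft, the acceptor terminus is unhindered, and oxa-Michael and aldol adducts can revert whereas the C–C adduct is the stable β-triketone enolate. The aryl silyl ether, the trisubstituted alkenes and the aroyl ketone are inert to the hindered base at low temperature.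

Step 14
Reactants: 24 (1S,5S,7R,8S)-bicyclic aldehyde
Product: 25 (1S,5S,7R,8S)-4-hydroxy-7-(1-hydroxyprop-2-en-1-yl)-8-methyl-1,5-bis(3-methylbut-2-en-1-yl)-8-(4-methylpent-3-en-1-yl)-3-{3-[(triisopropylsilyl)oxy]benzoyl}bicyclo[3.3.1]non-3-ene-2,9-dione (both carbinol epimers)
Conditions: CH2=CHMgBr (3.5 equiv), THF, −78 → −40 °C; then AcOH
Reagents that add atoms: vinylmagnesium bromide, C=C[Mg]Br
Why: Grignard addition to the aldehyde; the first equivalent turns the β-triketone into its magnesium enolate, which protects ring A, and the C9 ketone is shielded by two quaternary bridgeheads. The carbinol centre forms without control and is removed in step 16.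

Step 15
Reactants: 25 (1S,5S,7R,8S)-allylic alcohol (epimers)
Product: 27 (1S,5S,7R,8S)-7-[1-(acetyloxy)prop-2-en-1-yl]-4-hydroxy-8-methyl-1,5-bis(3-methylbut-2-en-1-yl)-8-(4-methylpent-3-en-1-yl)-3-{3-[(triisopropylsilyl)oxy]benzoyl}bicyclo[3.3.1]non-3-ene-2,9-dione (epimers), via enol acetate 26 (not isolated)
Conditions: Ac2O, pyridine, DMAP, CH2Cl2, 0 °C → rt; then MeOH, rt
Reagents that add atoms: acetic anhydride, CC(=O)OC(C)=O
Why: DMAP-catalysed acetylation of the secondary allylic alcohol; the triketone enol is acetylated too, but this vinylogous anhydride is cleaved selectively by DMAP-catalysed methanolysis in the same flask.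

Step 16
Reactants: 27 (1S,5S,7R,8S)-allylic acetate (epimers)
Product: 28 (1S,5S,7R,8S)-4-hydroxy-8-methyl-1,5-bis(3-methylbut-2-en-1-yl)-8-(4-methylpent-3-en-1-yl)-7-(prop-2-en-1-yl)-3-{3-[(triisopropylsilyl)oxy]benzoyl}bicyclo[3.3.1]non-3-ene-2,9-dione
Conditions: Pd(OAc)2 (cat.), PBu3, HCO2H, Et3N, THF, 65 °C
Reagents that add atoms: none
Why: Palladium-catalysed formate reduction of an allylic acetate (Tsuji–Trost ionisation by zerovalent palladium formed in the flask, then decarboxylation of the π-allylpalladium formate). With PBu3 the hydride goes to the substituted allyl terminus, so both epimers converge on the terminal alkene. Formic acid/triethylamine replaces an ammonium salt so that no ammonia can condense with the triketone.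

Step 17
Reactants: 28 (1S,5S,7R,8S)-7-allyl compound
Product: 29 (1S,5S,7R,8S)-4-hydroxy-8-methyl-1,5,7-tris(3-methylbut-2-en-1-yl)-8-(4-methylpent-3-en-1-yl)-3-{3-[(triisopropylsilyl)oxy]benzoyl}bicyclo[3.3.1]non-3-ene-2,9-dione
Conditions: second-generation Grubbs catalyst (cat.), 2-methylbut-2-ene (large excess), CH2Cl2, 40 °C
Reagents that add atoms: 2-methylbut-2-ene, CC=C(C)C
Why: Olefin cross-metathesis; the monosubstituted alkene is the only readily reacting olefin, the trisubstituted prenyl and homoprenyl alkenes are poor substrates for the catalyst, and the large excess of partner outruns ring closure between neighbouring side chains.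

Step 18
Reactants: 29 (1S,5S,7R,8S)-silyl ether
Product: 30 (1S,5S,7R,8S)-4-hydroxy-3-(3-hydroxybenzoyl)-8-methyl-1,5,7-tris(3-methylbut-2-en-1-yl)-8-(4-methylpent-3-en-1-yl)bicyclo[3.3.1]non-3-ene-2,9-dione (CNP0406274.2)
Conditions: Bu4NF, AcOH, THF, 0 °C
Reagents that add atoms: none
Why: Fluoride cleaves the aryl Si–O bond; acetic acid buffering keeps the medium from turning basic, so the β-triketone and the four stereocentres are untouched.

## Compound list

1 | phloroglucinol | Oc1cc(O)cc(O)c1 | starting material
2 | 1,3,5-tris(methoxymethoxy)benzene | COCOc1cc(OCOC)cc(OCOC)c1 | intermediate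
3 | 3-hydroxybenzoic acid | OC(=O)c1cccc(O)c1 | starting material
4 | triisopropylsilyl 3-[(triisopropylsilyl)oxy]benzoate | CC(C)[Si](OC(=O)c1cccc(O[Si](C(C)C)(C(C)C)C(C)C)c1)(C(C)C)C(C)C | intermediate (not isolated)
5 | 3-[(triisopropylsilyl)oxy]benzoic acid | OC(=O)c1cccc(O[Si](C(C)C)(C(C)C)C(C)C)c1 | intermediate
6 | 3-[(triisopropylsilyl)oxy]benzoyl chloride | ClC(=O)c1cccc(O[Si](C(C)C)(C(C)C)C(C)C)c1 | intermediate (not isolated)
7 | [2,4,6-tris(methoxymethoxy)phenyl]lithium | [Li]c1c(OCOC)cc(OCOC)cc1OCOC | intermediate (not isolated)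
8 | [2,4,6-tris(methoxymethoxy)phenyl]{3-[(triisopropylsilyl)oxy]phenyl}methanone | COCOc1cc(OCOC)c(C(=O)c2cccc(O[Si](C(C)C)(C(C)C)C(C)C)c2)c(OCOC)c1 | intermediate
9 | (2,4,6-trihydroxyphenyl){3-[(triisopropylsilyl)oxy]phenyl}methanone | Oc1cc(O)c(C(=O)c2cccc(O[Si](C(C)C)(C(C)C)C(C)C)c2)c(O)c1 | intermediate
10 | prenyl bromide | CC(C)=CCBr | starting material
11 | [2,4,6-trihydroxy-3,5-bis(3-methylbut-2-en-1-yl)phenyl]{3-[(triisopropylsilyl)oxy]phenyl}methanone | O=C(c1cccc(O[Si](C(C)C)(C(C)C)C(C)C)c1)c1c(O)c(CC=C(C)C)c(O)c(CC=C(C)C)c1O | intermediate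
12 | 5-bromo-2-methylpent-2-ene | CC(C)=CCCBr | starting material
13 | methyl but-2-ynoate | CC#CC(=O)OC | starting material
14 | (4-methylpent-3-en-1-yl)magnesium bromide | CC(C)=CCC[Mg]Br | intermediate (not isolated)
15 | (4-methylpent-3-en-1-yl)copper (monovalent copper, as its MgBr2 complex) | CC(C)=CCC[Cu] | intermediate (not isolated)
16 | [(1Z)-1-(methoxycarbonyl)-2,6-dimethylhepta-1,5-dien-1-yl]copper (copper cis to homoprenyl) | COC(=O)/C([Cu])=C(\C)CCC=C(C)C | intermediate (not isolated)
17 | methyl (2E)-3,7-dimethyl-2-[(4,4,5,5-tetramethyl-1,3,2-dioxaborolan-2-yl)methyl]octa-2,6-dienoate | COC(=O)/C(CB1OC(C)(C)C(C)(C)O1)=C(\C)CCC=C(C)C | intermediate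
18 | methyl (2E)-2-(hydroxymethyl)-3,7-dimethylocta-2,6-dienoate | COC(=O)/C(CO)=C(\C)CCC=C(C)C | intermediate
19 | methyl (2E)-2-{[3,5-dihydroxy-2,6-bis(3-methylbut-2-en-1-yl)-4-{3-[(triisopropylsilyl)oxy]benzoyl}phenoxy]methyl}-3,7-dimethylocta-2,6-dienoate | COC(=O)/C(COc1c(CC=C(C)C)c(O)c(C(=O)c2cccc(O[Si](C(C)C)(C(C)C)C(C)C)c2)c(O)c1CC=C(C)C)=C(\C)CCC=C(C)C | intermediate
20 | [2,6-dihydroxy-4-{[(2Z)-2-(hydroxymethyl)-3,7-dimethylocta-2,6-dien-1-yl]oxy}-3,5-bis(3-methylbut-2-en-1-yl)phenyl]{3-[(triisopropylsilyl)oxy]phenyl}methanone | OC/C(COc1c(CC=C(C)C)c(O)c(C(=O)c2cccc(O[Si](C(C)C)(C(C)C)C(C)C)c2)c(O)c1CC=C(C)C)=C(\C)CCC=C(C)C | intermediate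
21 | (2E)-2-{[3,5-dihydroxy-2,6-bis(3-methylbut-2-en-1-yl)-4-{3-[(triisopropylsilyl)oxy]benzoyl}phenoxy]methyl}-3,7-dimethylocta-2,6-dienal | O=C/C(COc1c(CC=C(C)C)c(O)c(C(=O)c2cccc(O[Si](C(C)C)(C(C)C)C(C)C)c2)c(O)c1CC=C(C)C)=C(\C)CCC=C(C)C | intermediate
22 | racemic dearomatised enal, (6S*)-ring carbon and (3S*)-side-chain carbon (both enantiomers) | CC(C)=CCC[C@@](C)(C(=C)C=O)[C@]1(CC=C(C)C)C(=O)C(C(=O)c2cccc(O[Si](C(C)C)(C(C)C)C(C)C)c2)=C(O)C(CC=C(C)C)=C1O.CC(C)=CCC[C@](C)(C(=C)C=O)[C@@]1(CC=C(C)C)C(=O)C(C(=O)c2cccc(O[Si](C(C)C)(C(C)C)C(C)C)c2)=C(O)C(CC=C(C)C)=C1O | intermediate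
23 | (6S)-6-[(3S)-2-formyl-3,7-dimethylocta-1,6-dien-3-yl]-3,5-dihydroxy-4,6-bis(3-methylbut-2-en-1-yl)-2-{3-[(triisopropylsilyl)oxy]benzoyl}cyclohexa-2,4-dien-1-one | CC(C)=CCC[C@@](C)(C(=C)C=O)[C@]1(CC=C(C)C)C(=O)C(C(=O)c2cccc(O[Si](C(C)C)(C(C)C)C(C)C)c2)=C(O)C(CC=C(C)C)=C1O | intermediate
24 | (1S,5S,7R,8S)-4-hydroxy-8-methyl-1,5-bis(3-methylbut-2-en-1-yl)-8-(4-methylpent-3-en-1-yl)-2,9-dioxo-3-{3-[(triisopropylsilyl)oxy]benzoyl}bicyclo[3.3.1]non-3-ene-7-carbaldehyde | CC(C)=CCC[C@@]1(C)[C@H](C=O)C[C@]2(CC=C(C)C)C(=O)[C@@]1(CC=C(C)C)C(=O)C(C(=O)c1cccc(O[Si](C(C)C)(C(C)C)C(C)C)c1)=C2O | intermediate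
25 | (1S,5S,7R,8S)-7-(1-hydroxyprop-2-en-1-yl) compound, both carbinol epimers | CC(C)=CCC[C@@]1(C)[C@H](C(O)C=C)C[C@]2(CC=C(C)C)C(=O)[C@@]1(CC=C(C)C)C(=O)C(C(=O)c1cccc(O[Si](C(C)C)(C(C)C)C(C)C)c1)=C2O | intermediate
26 | (1S,5S,7R,8S)-allylic acetate with O-acetylated triketone enol (drawn as the C4 enol ester), epimers | CC(C)=CCC[C@@]1(C)[C@H](C(OC(C)=O)C=C)C[C@]2(CC=C(C)C)C(=O)[C@@]1(CC=C(C)C)C(=O)C(C(=O)c1cccc(O[Si](C(C)C)(C(C)C)C(C)C)c1)=C2OC(C)=O | intermediate (not isolated)
27 | (1S,5S,7R,8S)-7-[1-(acetyloxy)prop-2-en-1-yl] compound, epimers | CC(C)=CCC[C@@]1(C)[C@H](C(OC(C)=O)C=C)C[C@]2(CC=C(C)C)C(=O)[C@@]1(CC=C(C)C)C(=O)C(C(=O)c1cccc(O[Si](C(C)C)(C(C)C)C(C)C)c1)=C2O | intermediate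
28 | (1S,5S,7R,8S)-4-hydroxy-8-methyl-1,5-bis(3-methylbut-2-en-1-yl)-8-(4-methylpent-3-en-1-yl)-7-(prop-2-en-1-yl)-3-{3-[(triisopropylsilyl)oxy]benzoyl}bicyclo[3.3.1]non-3-ene-2,9-dione | CC(C)=CCC[C@@]1(C)[C@H](CC=C)C[C@]2(CC=C(C)C)C(=O)[C@@]1(CC=C(C)C)C(=O)C(C(=O)c1cccc(O[Si](C(C)C)(C(C)C)C(C)C)c1)=C2O | intermediate
29 | (1S,5S,7R,8S)-4-hydroxy-8-methyl-1,5,7-tris(3-methylbut-2-en-1-yl)-8-(4-methylpent-3-en-1-yl)-3-{3-[(triisopropylsilyl)oxy]benzoyl}bicyclo[3.3.1]non-3-ene-2,9-dione | CC(C)=CCC[C@@]1(C)[C@H](CC=C(C)C)C[C@]2(CC=C(C)C)C(=O)[C@@]1(CC=C(C)C)C(=O)C(C(=O)c1cccc(O[Si](C(C)C)(C(C)C)C(C)C)c1)=C2O | intermediate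
30 | (1S,5S,7R,8S)-4-hydroxy-3-(3-hydroxybenzoyl)-8-methyl-1,5,7-tris(3-methylbut-2-en-1-yl)-8-(4-methylpent-3-en-1-yl)bicyclo[3.3.1]non-3-ene-2,9-dione | CC(C)=CCC[C@@]1(C)[C@H](CC=C(C)C)C[C@]2(CC=C(C)C)C(=O)[C@@]1(CC=C(C)C)C(=O)C(C(=O)c1cccc(O)c1)=C2O | target

## Step count and least certain steps

Total step count: 18. Longest linear sequence: 15 steps (steps 1, 3, 4, 5 and 8–18 from phloroglucinol; equally steps 2, 3, 4, 5 and 8–18 from 3-hydroxybenzoic acid).

**Step 13 (key step).** The most likely failure is attack of an enolate oxygen on C6, after which the C7 aldehyde enolate expels C1. This is an anionic reversal of the Claisen step that re-aromatises ring A; competing 1,2-addition to the formyl group is the second concern. The fallback sets out from 23 and activates the acceptor rather than the donor. Neutral silylation with N,O-bis(trimethylsilyl)acetamide gives the bis(trimethylsilyl) dienol ether F1, in which both enol oxygens are blocked. Catalytic Me3SiOTf in CH2Cl2 at −78 °C then promotes an intramolecular Mukaiyama–Michael addition of C5 to C6, and aqueous acidic work-up removes the silyl groups and equilibrates C7. The route is rejoined at 24.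

**Step 11 (Claisen rearrangement).** The tetrasubstituted enal can lose its geometry by a thermal 1,5-hydrogen shift to a dienol before it rearranges, which would scramble C8. The product can also undergo a second [3,3] shift through the C9 enol to C5, or cyclise prematurely. The fallback sets out from 20 and rearranges at the alcohol oxidation level, where the alkene cannot enolise and no Michael acceptor is present. Heating 20 in toluene gives the racemic dearomatised allylic alcohol F2, and MnO2 oxidation of its primary allylic alcohol returns to the route at 22.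

**Step 12 (resolution).** Tautomer-broadened peaks or on-column cyclisation of the reactive enal may give poor separation. The fallback sets out from 22. The ring is closed on the racemate under the conditions of step 13 to give racemic bicyclic aldehyde F3, a robust β-triketone. This is resolved classically by crystallising its salt with N,N-dimethyl-1-phenylethylamine, ammonium enolate F4 (one enantiomer of the amine is used, chosen so that the salt of 24 is the less soluble one). Acidification returns to the route at 24.

**Step 9 (ester reduction).** Hydride may attack the aroyl ketone, giving over-reduction to the benzhydrol and products derived from it. The fallback sets out from 18 and finishes the redox adjustment before the benzophenone is present: silylation with TBSCl and imidazole gives silyl ether F5, i-Bu2AlH reduction gives allylic alcohol F6, MnO2 oxidation gives enal F7, HF·pyridine gives hydroxy enal F8, and Mitsunobu coupling of F8 with 11 returns to the route at 21.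

**Step 6 (carbocupration and alkylation).** Warming during the slow alkylation may isomerise the alkenylcopper through its allenoate form, which would leak alkene geometry and hence the C8 configuration. The fallback sets out from 12 and 13. The alkenylcopper 16 is generated as before but quenched at −78 °C with I2, a fast trapping that needs no warming, to give iodo ester F9. A Stille coupling of F9 with Bu3SnCH2OH and Pd(PPh3)4 (zerovalent palladium) proceeds with retention and returns to the route at 18.

## Further compounds

F1 | step 13 | bis(trimethylsilyl) dienol ether of 23 (O4 and O9 silylated, C1 S, C8 S) | CC(C)=CCC[C@@](C)(C(=C)C=O)[C@]1(CC=C(C)C)C(=O)C(C(=O)c2cccc(O[Si](C(C)C)(C(C)C)C(C)C)c2)=C(O[Si](C)(C)C)C(CC=C(C)C)=C1O[Si](C)(C)C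
F2 | step 11 | racemic dearomatised allylic alcohol, CH2OH analogue of 22 (C1 S*, C8 S*, both enantiomers) | CC(C)=CCC[C@@](C)(C(=C)CO)[C@]1(CC=C(C)C)C(=O)C(C(=O)c2cccc(O[Si](C(C)C)(C(C)C)C(C)C)c2)=C(O)C(CC=C(C)C)=C1O.CC(C)=CCC[C@](C)(C(=C)CO)[C@@]1(CC=C(C)C)C(=O)C(C(=O)c2cccc(O[Si](C(C)C)(C(C)C)C(C)C)c2)=C(O)C(CC=C(C)C)=C1O
F3 | step 12 | racemic bicyclic aldehyde (24 and its enantiomer) | CC(C)=CCC[C@@]1(C)[C@H](C=O)C[C@]2(CC=C(C)C)C(=O)[C@@]1(CC=C(C)C)C(=O)C(C(=O)c1cccc(O[Si](C(C)C)(C(C)C)C(C)C)c1)=C2O.CC(C)=CCC[C@]1(C)[C@@H](C=O)C[C@@]2(CC=C(C)C)C(=O)[C@]1(CC=C(C)C)C(=O)C(C(=O)c1cccc(O[Si](C(C)C)(C(C)C)C(C)C)c1)=C2O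
F4 | step 12 | N,N-dimethyl-1-phenylethylammonium enolate of 24 (cation drawn without its configuration) | CC(c1ccccc1)[NH+](C)C.CC(C)=CCC[C@@]1(C)[C@H](C=O)C[C@]2(CC=C(C)C)C(=O)[C@@]1(CC=C(C)C)C(=O)C(C(=O)c1cccc(O[Si](C(C)C)(C(C)C)C(C)C)c1)=C2[O-]
F5 | step 9 | methyl (2E)-2-({[tert-butyl(dimethyl)silyl]oxy}methyl)-3,7-dimethylocta-2,6-dienoate | COC(=O)/C(CO[Si](C)(C)C(C)(C)C)=C(\C)CCC=C(C)C
F6 | step 9 | (2Z)-2-({[tert-butyl(dimethyl)silyl]oxy}methyl)-3,7-dimethylocta-2,6-dien-1-ol | OC/C(CO[Si](C)(C)C(C)(C)C)=C(\C)CCC=C(C)C
F7 | step 9 | (2E)-2-({[tert-butyl(dimethyl)silyl]oxy}methyl)-3,7-dimethylocta-2,6-dienal | O=C/C(CO[Si](C)(C)C(C)(C)C)=C(\C)CCC=C(C)C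
F8 | step 9 | (2E)-2-(hydroxymethyl)-3,7-dimethylocta-2,6-dienal | O=C/C(CO)=C(\C)CCC=C(C)C
F9 | step 6 | methyl (2Z)-2-iodo-3,7-dimethylocta-2,6-dienoate | COC(=O)/C(I)=C(\C)CCC=C(C)C
A1 | alternative 1 | 2-(6-methylhepta-1,5-dien-2-yl)-2-(3-methylbut-2-en-1-yl)-4-[(2E)-4-oxobut-2-en-1-yl]cyclohexane-1,3-dione, configured as drawn | CC(C)=CCCC(=C)[C@]1(CC=C(C)C)C(=O)CC[C@H](C/C=C/C=O)C1=O
A2 | alternative 1 | bicyclo[3.3.1]nonane-2,9-dione with C7 formylmethyl group | CC(C)=CCC[C@@]1(C)[C@H](CC=O)C[C@@H]2C(=O)[C@@]1(CC=C(C)C)C(=O)CC2
A3 | alternative 2 | tert-butyldimethylsilyl enol ether of the ring B cyclohexanone bearing a 3-ethoxyprop-2-ynoyl group on C1 | CC(C)=CCC[C@@]1(C)[C@H](CC=C(C)C)CC(CC=C(C)C)=C(O[Si](C)(C)C(C)(C)C)[C@@]1(CC=C(C)C)C(=O)C#COCC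
A4 | alternative 2 | bicyclic vinylogous ethyl ester lacking the C3 aroyl group | CC(C)=CCC[C@@]1(C)[C@H](CC=C(C)C)C[C@]2(CC=C(C)C)C(=O)[C@@]1(CC=C(C)C)C(=O)C=C2OCC
A5 | alternative 3 | ring B cyclohexanone with methyl ester on C1 and aroylacetyl chain on C5 | CC(C)=CCC[C@@]1(C)[C@H](CC=C(C)C)C[C@@](CC=C(C)C)(C(=O)CC(=O)c2cccc(O[Si](C)(C)C(C)(C)C)c2)C(=O)[C@@]1(CC=C(C)C)C(=O)OC
A6 | alternative 3 | tert-butyldimethylsilyl ether of the target | CC(C)=CCC[C@@]1(C)[C@H](CC=C(C)C)C[C@]2(CC=C(C)C)C(=O)[C@@]1(CC=C(C)C)C(=O)C(C(=O)c1cccc(O[Si](C)(C)C(C)(C)C)c1)=C2O
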